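Atom labels used throughout: the flavanone half has O1, C2, C3, C4, benzo ring A and 2-aryl ring B; the flavan half has O1', C2' to C8a', benzo ring D and 2'-aryl ring E. The route has compounds 1–23; 23 is the target.

## The problem

The target 23 is a flavanone–flavan dimer. A 5,7-dihydroxy-2-(4-hydroxyphenyl)chroman-4-one is joined to a (2'R)-5'-hydroxy-2'-(4-hydroxyphenyl)chromane by the C3–C8' bond and by the ether bridge C2–O7'. C2 is therefore a diaryl ketal carbon shared by the pyranone ring and a dihydrofuran ring. There are three stereocentres: C2' (R), C3 (S) and C2 (S). The six-membered ring can only be fused cis to the five-membered one, so C3 can dictate C2, whereas C2' is too remote to control either. The route must therefore set C2' and C3 independently and let C3 relay to C2. The fragile points are the C3–H bond (α to the C4 ketone and benzylic to ring D) and the ketal: C2 ionises easily and the cation can lose the C3 proton to give an aromatic 2-aryl-3-aroylbenzofuran. Five free phenols and two benzylic C–O bonds further exclude strong acid, strong base and unselective oxidants near the end. The feature that invites the key step is that C3 carries an aryl donor (C8' of ring D) and an acyl acceptor (C4=O on ring A), the pattern of a donor/acceptor carbene. Its neighbour C2 is the benzylic carbon of ring B bound to O7', which in a precursor is the CH2 of a 4-oxybenzyl ether on O7', five atoms from C3.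

## Retrosynthesis

**23 ⇒ 22 (two O–benzyl bonds).** The hydroxyls on ring D (O5') and ring E (O4'') are kept as benzyl ethers to the end. A free ring E phenol would make C2'–H as oxidisable as C2–H, and a free ring D phenol would make ring D an easy target for the oxidant. Benzyl is orthogonal to the silyl ethers that must fall earlier and comes off under neutral hydrogenolysis. The forward step must spare the ketal and the flavan C2'–O1' bond.

**22 ⇒ 20 (O1–C2 bond, through quinone methide 21).** Cutting O1–C2 leaves 20, a 2-aryl-3-aroyl-2,3-dihydrobenzofuran with one ring fewer. Cutting C2–O7' instead would need a labile hemiketal (see Alternative 3). Cutting C2–C3 at the ketal level would need an acetal precursor that cannot be carried through a synthesis. Direct hydride abstraction from a fully protected substrate is rejected: the flavan C4'H2 group (benzylic to the trioxygenated ring D) and C2'–H are at least as hydridic as C2–H. In 20 the ring B phenol is therefore free, so that oxidation is gated to C2 through quinone methide 21, and a ring A ortho-hydroxyl is free to close the ring. The forward step must close O1–C2 faster than C3 loses its proton; C3 then fixes C2.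

**20 ⇒ 19 (four O–Si bonds).** The ring A and ring B oxygens are carried as triisopropylsilyl ethers. On ring A the bulk shields the ortho oxygens from the carbene and resists silyl transfer to an enolate. On ring B the silyloxy group is a donor that survives the bases of the fragment synthesis. Removal must be buffered so that neither C3 enolises nor the ring B phenoxide expels O7'.

**19 ⇒ 18 (C2–C3 bond; key step).** This cut removes the dihydrofuran ring and both of its stereocentres and leaves diazo ketone 18, in which only C2' is stereogenic. It is preferred over a C2–O7' closure by conjugate addition, which would be a 5-endo process with no handle on C3. The forward reaction is a catalyst-controlled carbene insertion into one of the two diastereotopic hydrogens of the O7'–CH2 group.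

**18 ⇒ 17 ⇒ 14 + 16 (C=N2, then C3–C8').** Diazo transfer traces 18 to deoxybenzoin 17. The C3–C8' bond is cut to aryl bromide 14 and methyl ketone 16, a ketone α-arylation that joins the two halves in one step. Ketone 16 comes in one step from commercial 2,4,6-trihydroxyacetophenone 15. The coupling must tolerate a bromide with two ortho oxygens.

**14 ⇒ 13 ⇒ 12 ⇒ 11 (C8'–Br, O1'–C2', carbinol C–H).** Bromine is placed last on flavan 13. The pyran ring is opened at O1'–C2' to phenol-carbinol 12, whose Mitsunobu closure inverts the carbinol centre. Carbinol 12 comes from ketone 11 by asymmetric transfer hydrogenation. This places the only reagent-controlled step of the flavan half on a simple aryl alkyl ketone.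

**11 ⇒ 10 ⇒ 6 + 9 (C=C).** The three-carbon chain is cut at the enone double bond of 10 to salicylaldehyde 6 and acyl ylide 9, made from bromo ketone 7 through phosphonium salt 8. A Wittig reaction is chosen over an aldol condensation because hydroxide would cleave the ring B silyl ether and the resulting 4-hydroxybenzyl ether would fragment.

**6 ⇒ 5 ⇒ 4 + 3; 3 ⇐ 2 ⇐ 1.** The three hydroxyls of 2,4,6-trihydroxybenzaldehyde 4 are told apart by the formyl group. The para hydroxyl, which is not chelated, takes the 4-silyloxybenzyl group from alcohol 3 to give 5. One chelated ortho hydroxyl is then benzylated to give 6, and the other stays free for the later ring closure. Alcohol 3 comes from 4-hydroxybenzaldehyde 1 by silylation (2) and reduction.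

## Roads not taken

**Alternative 1:** The cut runs through ring A (C4a–C5), which would be grown from triacetic acid lactone A2 attached to the ketone carbon. In the forward step Mg(OMe)2 in methanol opens the pyrone, and the methylene carbon (future C4a) attacks the ester carbonyl (future C5). This Claisen-type aromatisation gives the 2,4,6-trihydroxybenzoyl group on the flavan-fused 2-arylbenzofuran A1.
- Merits: a cheap pyrone, no diazo compound, and every intermediate up to A1 is a flat arene with no epimerisable centre.
- Weak points: ring A is the one part of the target that can be bought (15), and the Claisen mode must beat aldol closure and re-lactonisation. Above all, A1 still lacks both C2 and C3. A ring A hydroxyl would have to add across the furan C2=C3 bond, against furan aromaticity and vinylogous ester conjugation, with only the remote C2' to choose the face.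
- Comparison: A1 is more robust than 19 and 20, and the road to it is free of the epimerisation worry that the chosen plan carries from step 14 to step 16. The chosen plan sets against this a catalyst-defined C3 and a ring closure that starts from an electrophilic C2, not from an aromatic furan. A benzofuran of the A1 type is in fact the sink that the chosen endgame must avoid.

**Alternative 2:** Four bonds of ring A are cut (C8–C8a, C5–C6, C7–C8, C4a–C5) and ring A is built last by Danheiser benzannulation. A diazo ketone undergoes photochemical Wolff rearrangement to a vinylketene, which adds to (triisopropylsilyloxy)acetylene A4 and electrocyclises on heating. The product A3 is the target as its 7-O-silyl tribenzyl ether with the 5-hydroxyl free.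
- Merits: high convergence, ring A regiochemistry fixed by mechanism, the 5- and 7-oxygens distinguished, and ring A never exposed to an oxidant.
- Weak points: the benzannulation substrate must already hold the cis-fused ketal with C2 and C3 set, so the central stereochemical problem is moved upstream, not solved. Irradiation and heating act on an enolisable ketal, and several steps are spent on a ring that is commercial.
- Comparison: it is better in convergence and in sparing ring A from oxidation. The chosen plan sets against this ring A in one step (16 from 15) and an explicit answer to how C3 and C2 arise.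

**Alternative 3:** The O7'–C7' bond of the furan ring is cut. Pd(OAc)2 with PhI(OAc)2 and Li2CO3 would use the C2 hemiketal hydroxyl to direct palladation of the ring D C7'–H bond and close the furan ring by C–O bond formation. This gives pentaacetate A5 and freezes the mobile C2/C3 pair as the cis-fused ketal.
- Merits: C2 is at the ketal oxidation level from the start, so no late oxidation and no quinone methide are needed; in this respect it is better than the chosen plan. Ring D also needs one oxygen less.
- Weak points: hydroxyl-directed C–H alkoxylation is established for stable tertiary alcohols. Here the directing group is a hemiketal in equilibrium with an open 1,3-diketone that dehydrates to a flavone or benzofuran under base and oxidant. C3 stays mobile until the key step and would be selected only by the remote C2'.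
- Comparison: it is shorter on paper and free of the C2 oxidation risk. The chosen plan sets against this absolute control of C3 by a chiral catalyst, in a key step of a known class on a configurationally stable substrate.

Key step: step 14

Assumption: the asymmetric induction known for Rh2(PTTL)4 with aryldiazoacetates is taken to hold for diazo ketone 18; a trial shows its sense and settles the choice of catalyst enantiomer.

## Route

Step 1
Reactants: 1 4-hydroxybenzaldehyde
Product: 2 4-(triisopropylsilyloxy)benzaldehyde
Conditions: TIPSCl, imidazole, DMF, rt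
Reagents that add atoms: triisopropylsilyl chloride, CC(C)[Si](Cl)(C(C)C)C(C)C
Why: Imidazole-promoted silylation of a phenol; the triisopropylsilyl ether is chosen because it should survive carbonate, tert-butoxide and DBU in later steps.

Step 2
Reactants: 2 4-(triisopropylsilyloxy)benzaldehyde
Product: 3 [4-(triisopropylsilyloxy)phenyl]methanol
Conditions: NaBH4, MeOH/THF, 0 °C
Reagents that add atoms: none
Why: Borohydride reduction of an aryl aldehyde; the aryl silyl ether should be untouched at 0 °C.

Step 3
Reactants: 4 2,4,6-trihydroxybenzaldehyde; 3 [4-(triisopropylsilyloxy)phenyl]methanol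
Product: 5 2,6-dihydroxy-4-{[4-(triisopropylsilyloxy)phenyl]methoxy}benzaldehyde
Conditions: PPh3, DIAD, THF, 0 °C to rt
Reagents that add atoms: none
Why: Mitsunobu etherification; the para hydroxyl of 4 is the most acidic and the only one not hydrogen-bonded to the formyl group, so one equivalent of 3 should alkylate it selectively.

Step 4
Reactants: 5 2,6-dihydroxy-4-{[4-(triisopropylsilyloxy)phenyl]methoxy}benzaldehyde
Product: 6 2-(benzyloxy)-6-hydroxy-4-{[4-(triisopropylsilyloxy)phenyl]methoxy}benzaldehyde
Conditions: BnBr (1.05 equiv), K2CO3, DMF, rt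
Reagents that add atoms: benzyl bromide, BrCc1ccccc1
Why: Williamson etherification; once one ortho hydroxyl is benzylated the other stays chelated to the aldehyde and is kept free for the later pyran closure.

Step 5
Reactants: 7 2-bromo-1-[4-(benzyloxy)phenyl]ethan-1-one
Product: 9 1-[4-(benzyloxy)phenyl]-2-(triphenyl-λ5-phosphanylidene)ethan-1-one, via phosphonium bromide 8 (not isolated)
Conditions: PPh3, toluene, rt; then aq. Na2CO3, CH2Cl2
Reagents that add atoms: triphenylphosphine, c1ccc(cc1)P(c1ccccc1)c1ccccc1
Why: Quaternisation of PPh3 by the α-bromo ketone and deprotonation of the acidic phosphonium salt give the stabilised acyl ylide.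

Step 6
Reactants: 6 2-(benzyloxy)-6-hydroxy-4-{[4-(triisopropylsilyloxy)phenyl]methoxy}benzaldehyde; 9 acyl ylide
Product: 10 (E)-3-[2-(benzyloxy)-6-hydroxy-4-{[4-(triisopropylsilyloxy)phenyl]methoxy}phenyl]-1-[4-(benzyloxy)phenyl]prop-2-en-1-one
Conditions: toluene, 110 °C
Reagents that add atoms: none
Why: Wittig olefination with a stabilised ylide gives the E enone under neutral conditions, avoiding the hydroxide of a Claisen–Schmidt condensation, which would cleave the aryl silyl ether and fragment the resulting 4-hydroxybenzyl ether.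

Step 7
Reactants: 10 enone
Product: 11 3-[2-(benzyloxy)-6-hydroxy-4-{[4-(triisopropylsilyloxy)phenyl]methoxy}phenyl]-1-[4-(benzyloxy)phenyl]propan-1-one
Conditions: H2 (1 atm), Pd/C, Ph2S (cat.), EtOAc, rt
Reagents that add atoms: none
Why: Heterogeneous hydrogenation of the enone C=C; the sulfide-poisoned catalyst should leave the benzyl-type ethers and the aryl ketone intact.

Step 8
Reactants: 11 saturated ketone
Product: 12 (1S)-3-[2-(benzyloxy)-6-hydroxy-4-{[4-(triisopropylsilyloxy)phenyl]methoxy}phenyl]-1-[4-(benzyloxy)phenyl]propan-1-ol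
Conditions: RuCl[(S,S)-TsDPEN](p-cymene) (2 mol %), HCO2H/Et3N (5:2), EtOAc, 35 °C
Reagents that add atoms: none
Why: Noyori asymmetric transfer hydrogenation of an aryl alkyl ketone; the (S,S)-catalyst should give the (S)-carbinol as with other aryl alkyl ketones, and the free phenol is tolerated in the formic acid medium.

Step 9
Reactants: 12 (S)-carbinol
Product: 13 (2R)-5-(benzyloxy)-2-[4-(benzyloxy)phenyl]-7-{[4-(triisopropylsilyloxy)phenyl]methoxy}-3,4-dihydro-2H-chromene
Conditions: PPh3, DIAD, THF, 0 °C
Reagents that add atoms: none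
Why: Intramolecular Mitsunobu etherification; SN2 displacement of the activated benzylic alcohol by the phenol closes the pyran ring with inversion, turning the (S)-carbinol into the (2R)-flavan.

Step 10
Reactants: 13 (2R)-flavan
Product: 14 (2R)-8-bromo-5-(benzyloxy)-2-[4-(benzyloxy)phenyl]-7-{[4-(triisopropylsilyloxy)phenyl]methoxy}-3,4-dihydro-2H-chromene
Conditions: NBS (1.0 equiv), CH2Cl2, −78 to 0 °C
Reagents that add atoms: N-bromosuccinimide, O=C1CCC(=O)N1Br
Why: Electrophilic aromatic bromination; ring D is by far the most electron-rich arene, and C8 (between O7 and O1) is the position attacked in 5,7-di-O-alkyl flavans, C6 being flanked by two benzyloxy-type groups.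

Step 11
Reactants: 15 1-(2,4,6-trihydroxyphenyl)ethan-1-one
Product: 16 1-[2,4,6-tris(triisopropylsilyloxy)phenyl]ethan-1-one
Conditions: TIPSOTf (3.3 equiv), 2,6-lutidine, CH2Cl2, 0 °C to rt
Reagents that add atoms: triisopropylsilyl trifluoromethanesulfonate, CC(C)[Si](OS(=O)(=O)C(F)(F)F)(C(C)C)C(C)C
Why: Silyl triflate silylation, strong enough to engage the two hydroxyls chelated to the ketone; the bulky groups later shield the ortho oxygens from the carbene and resist migration to an enolate oxygen.

Step 12
Reactants: 14 8-bromoflavan; 16 tris(silyloxy)acetophenone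
Product: 17 2-[(2R)-5-(benzyloxy)-2-[4-(benzyloxy)phenyl]-7-{[4-(triisopropylsilyloxy)phenyl]methoxy}-3,4-dihydro-2H-chromen-8-yl]-1-[2,4,6-tris(triisopropylsilyloxy)phenyl]ethan-1-one
Conditions: Pd(OAc)2 (5 mol %), XPhos (10 mol %), NaOtBu (2.2 equiv), toluene, 80 °C
Reagents that add atoms: none
Why: Palladium-catalysed ketone α-arylation; a bulky dialkylbiarylphosphine on zerovalent palladium should permit oxidative addition and reductive elimination at the doubly ortho-substituted bromide, and the more acidic product rests as its enolate, which blocks a second arylation.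

Step 13
Reactants: 17 deoxybenzoin
Product: 18 2-diazo-2-[(2R)-5-(benzyloxy)-2-[4-(benzyloxy)phenyl]-7-{[4-(triisopropylsilyloxy)phenyl]methoxy}-3,4-dihydro-2H-chromen-8-yl]-1-[2,4,6-tris(triisopropylsilyloxy)phenyl]ethan-1-one
Conditions: p-ABSA, DBU, MeCN/toluene, 0 °C to rt
Reagents that add atoms: 4-acetamidobenzenesulfonyl azide, CC(=O)Nc1ccc(cc1)S(=O)(=O)N=[N+]=[N-]
Why: Regitz diazo transfer to a benzylic ketone, whose α-hydrogens are acidic enough for DBU.

Step 14
Reactants: 18 α-aryl-α-diazo ketone
Product: 19 [(2R,8S,9R)-5-(benzyloxy)-2-[4-(benzyloxy)phenyl]-8-[4-(triisopropylsilyloxy)phenyl]-3,4,8,9-tetrahydro-2H-furo[2,3-h]chromen-9-yl][2,4,6-tris(triisopropylsilyloxy)phenyl]methanone (aryl at C8 and aroyl at C9 cis; C8 and C9 are C2 and C3 of the target)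
Conditions: Rh2(PTTL)4 (2 mol %, the enantiomer that delivers 19), toluene, 0 °C to rt, slow addition of 18
Reagents that add atoms: none
Why: Dirhodium tetrakis[N-phthaloyl-tert-leucinate] takes up the diazo carbon and dinitrogen is lost, giving a rhodium carbene at C3 flanked by the ring D donor and the aroyl acceptor. In a three-centre transition state a hydrogen of the O7'–CH2 group moves to C3 as the C2–C3 bond forms; the closest known reaction type is the enantioselective intramolecular C–H insertion of aryl diazo carbonyl compounds into 2-benzyloxy groups, which gives cis-2-aryl-2,3-dihydrobenzofurans. The dihydrofuran ring closes by 1,5-insertion, with the carbene carbon and the C–H carbon linked through C8', C7' and O7'. Both new stereocentres are set in this step by the chiral carboxylate ligands, which select one of the two diastereotopic benzylic hydrogens (hence the C3 configuration) and hold aryl and aroyl cis; the remote C2' centre should not interfere. Site selectivity is needed against other C–H bonds and against the ring A oxygens: the O7'–CH2 group is the only activated C–H bond that can reach C3 through a five-membered arrangement, since C2'–H points away inside the chroman ring and the two benzyl ethers are remote. The triisopropylsilyl groups shield the ring A oxygens from ylide formation, and the 4-silyloxy group makes the benzylic hydrogens more hydridic. Work-up and chromatography avoid base, because C3 is epimerisable.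

Step 15
Reactants: 19 cis-dihydrobenzofuran
Product: 20 [(2R,8S,9R)-5-(benzyloxy)-2-[4-(benzyloxy)phenyl]-8-(4-hydroxyphenyl)-3,4,8,9-tetrahydro-2H-furo[2,3-h]chromen-9-yl](2,4,6-trihydroxyphenyl)methanone
Conditions: Bu4NF/AcOH (1:1, 5 equiv), THF, 0 °C
Reagents that add atoms: none
Why: Fluoride cleaves the four aryl silyl ethers; acetic acid keeps the ring B phenol protonated so that it cannot expel O7' through a quinone methide, and keeps C3 from enolising.

Step 16
Reactants: 20 tetraphenol
Product: 22 (2S,3S,2'R)-5'-O,4''-O-dibenzyl ether of 23 (cis-fused ketal), via quinone methide 21 (not isolated)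
Conditions: DDQ (1.05 equiv), 4 Å MS, MeCN, −30 to 0 °C
Reagents that add atoms: none
Why: Proposed new method: DDQ should take a hydride from C2–H, which is activated by the free 4-hydroxyphenyl group of ring B and by O7', giving quinone methide 21; the chelated ortho hydroxyl of ring A, held beside C2 by the C3–C4 tether, then adds in a 6-exo-trig 1,6-addition that restores ring B and can only give the cis-fused ketal, so C3 sets C2, and the ketal carbon has no hydrogen left for further oxidation; the closest known reaction types are the DDQ oxidation of 4-hydroxybenzyl compounds to quinone methides with capture by oxygen nucleophiles and the oxidative conversion of B-type into A-type proanthocyanidins through a ring B quinone methide, whereas 2,3-dihydrobenzofurans themselves are normally dehydrogenated by DDQ.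

Step 17
Reactants: 22 dibenzyl ketal
Product: 23 target CNP0179743.1: (2S,3S)-5,7-dihydroxy-2-(4-hydroxyphenyl)chroman-4-one joined through C3–C8' and C2–O7' to (2'R)-5'-hydroxy-2'-(4-hydroxyphenyl)chromane
Conditions: H2 (1 atm), Pd/C, EtOAc/MeOH, rt
Reagents that add atoms: none
Why: Hydrogenolysis of the two aryl benzyl ethers under neutral conditions; the ketal carbon bears no hydrogen, and the aryl ketone and the chroman C–O bond should not be reduced under these mild conditions.

## Compound list

1 | 4-hydroxybenzaldehyde | O=Cc1ccc(O)cc1 | starting material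
2 | 4-(triisopropylsilyloxy)benzaldehyde | O=Cc1ccc(O[Si](C(C)C)(C(C)C)C(C)C)cc1 | intermediate
3 | [4-(triisopropylsilyloxy)phenyl]methanol | OCc1ccc(O[Si](C(C)C)(C(C)C)C(C)C)cc1 | intermediate
4 | 2,4,6-trihydroxybenzaldehyde | O=Cc1c(O)cc(O)cc1O | starting material
5 | 2,6-dihydroxy-4-{[4-(triisopropylsilyloxy)phenyl]methoxy}benzaldehyde | O=Cc1c(O)cc(OCc2ccc(O[Si](C(C)C)(C(C)C)C(C)C)cc2)cc1O | intermediate
6 | 2-(benzyloxy)-6-hydroxy-4-{[4-(triisopropylsilyloxy)phenyl]methoxy}benzaldehyde | O=Cc1c(O)cc(OCc2ccc(O[Si](C(C)C)(C(C)C)C(C)C)cc2)cc1OCc1ccccc1 | intermediate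
7 | 2-bromo-1-[4-(benzyloxy)phenyl]ethan-1-one | O=C(CBr)c1ccc(OCc2ccccc2)cc1 | starting material
8 | {2-[4-(benzyloxy)phenyl]-2-oxoethyl}triphenylphosphonium bromide | O=C(C[P+](c1ccccc1)(c1ccccc1)c1ccccc1)c1ccc(OCc2ccccc2)cc1.[Br-] | intermediate
9 | 1-[4-(benzyloxy)phenyl]-2-(triphenyl-λ5-phosphanylidene)ethan-1-one | O=C(C=P(c1ccccc1)(c1ccccc1)c1ccccc1)c1ccc(OCc2ccccc2)cc1 | intermediate
10 | (E)-3-[2-(benzyloxy)-6-hydroxy-4-{[4-(triisopropylsilyloxy)phenyl]methoxy}phenyl]-1-[4-(benzyloxy)phenyl]prop-2-en-1-one | O=C(/C=C/c1c(O)cc(OCc2ccc(O[Si](C(C)C)(C(C)C)C(C)C)cc2)cc1OCc1ccccc1)c1ccc(OCc2ccccc2)cc1 | intermediate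
11 | 3-[2-(benzyloxy)-6-hydroxy-4-{[4-(triisopropylsilyloxy)phenyl]methoxy}phenyl]-1-[4-(benzyloxy)phenyl]propan-1-one | O=C(CCc1c(O)cc(OCc2ccc(O[Si](C(C)C)(C(C)C)C(C)C)cc2)cc1OCc1ccccc1)c1ccc(OCc2ccccc2)cc1 | intermediate
12 | (1S)-3-[2-(benzyloxy)-6-hydroxy-4-{[4-(triisopropylsilyloxy)phenyl]methoxy}phenyl]-1-[4-(benzyloxy)phenyl]propan-1-ol | O[C@@H](CCc1c(O)cc(OCc2ccc(O[Si](C(C)C)(C(C)C)C(C)C)cc2)cc1OCc1ccccc1)c1ccc(OCc2ccccc2)cc1 | intermediate
13 | (2R)-5-(benzyloxy)-2-[4-(benzyloxy)phenyl]-7-{[4-(triisopropylsilyloxy)phenyl]methoxy}-3,4-dihydro-2H-chromene | c1c(OCc2ccc(O[Si](C(C)C)(C(C)C)C(C)C)cc2)cc(OCc2ccccc2)c2c1O[C@@H](c1ccc(OCc3ccccc3)cc1)CC2 | intermediate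
14 | (2R)-8-bromo-5-(benzyloxy)-2-[4-(benzyloxy)phenyl]-7-{[4-(triisopropylsilyloxy)phenyl]methoxy}-3,4-dihydro-2H-chromene | Brc1c(OCc2ccc(O[Si](C(C)C)(C(C)C)C(C)C)cc2)cc(OCc2ccccc2)c2c1O[C@@H](c1ccc(OCc3ccccc3)cc1)CC2 | intermediate
15 | 1-(2,4,6-trihydroxyphenyl)ethan-1-one | CC(=O)c1c(O)cc(O)cc1O | starting material
16 | 1-[2,4,6-tris(triisopropylsilyloxy)phenyl]ethan-1-one | CC(=O)c1c(O[Si](C(C)C)(C(C)C)C(C)C)cc(O[Si](C(C)C)(C(C)C)C(C)C)cc1O[Si](C(C)C)(C(C)C)C(C)C | intermediate
17 | 2-[(2R)-5-(benzyloxy)-2-[4-(benzyloxy)phenyl]-7-{[4-(triisopropylsilyloxy)phenyl]methoxy}-3,4-dihydro-2H-chromen-8-yl]-1-[2,4,6-tris(triisopropylsilyloxy)phenyl]ethan-1-one | O=C(Cc1c(OCc2ccc(O[Si](C(C)C)(C(C)C)C(C)C)cc2)cc(OCc2ccccc2)c2c1O[C@@H](c1ccc(OCc3ccccc3)cc1)CC2)c1c(O[Si](C(C)C)(C(C)C)C(C)C)cc(O[Si](C(C)C)(C(C)C)C(C)C)cc1O[Si](C(C)C)(C(C)C)C(C)C | intermediate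
18 | 2-diazo-2-[(2R)-5-(benzyloxy)-2-[4-(benzyloxy)phenyl]-7-{[4-(triisopropylsilyloxy)phenyl]methoxy}-3,4-dihydro-2H-chromen-8-yl]-1-[2,4,6-tris(triisopropylsilyloxy)phenyl]ethan-1-one | O=C(c1c(O[Si](C(C)C)(C(C)C)C(C)C)cc(O[Si](C(C)C)(C(C)C)C(C)C)cc1O[Si](C(C)C)(C(C)C)C(C)C)C(=[N+]=[N-])c1c(OCc2ccc(O[Si](C(C)C)(C(C)C)C(C)C)cc2)cc(OCc2ccccc2)c2c1O[C@@H](c1ccc(OCc3ccccc3)cc1)CC2 | intermediate
19 | [(2R,8S,9R)-5-(benzyloxy)-2-[4-(benzyloxy)phenyl]-8-[4-(triisopropylsilyloxy)phenyl]-3,4,8,9-tetrahydro-2H-furo[2,3-h]chromen-9-yl][2,4,6-tris(triisopropylsilyloxy)phenyl]methanone | O=C(c1c(O[Si](C(C)C)(C(C)C)C(C)C)cc(O[Si](C(C)C)(C(C)C)C(C)C)cc1O[Si](C(C)C)(C(C)C)C(C)C)[C@H]1[C@@H](c2ccc(O[Si](C(C)C)(C(C)C)C(C)C)cc2)Oc2cc(OCc4ccccc4)c3c(c12)O[C@@H](c1ccc(OCc4ccccc4)cc1)CC3 | intermediate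
20 | [(2R,8S,9R)-5-(benzyloxy)-2-[4-(benzyloxy)phenyl]-8-(4-hydroxyphenyl)-3,4,8,9-tetrahydro-2H-furo[2,3-h]chromen-9-yl](2,4,6-trihydroxyphenyl)methanone | O=C(c1c(O)cc(O)cc1O)[C@H]1[C@@H](c2ccc(O)cc2)Oc2cc(OCc4ccccc4)c3c(c12)O[C@@H](c1ccc(OCc4ccccc4)cc1)CC3 | intermediate
21 | [(2R,9R)-5-(benzyloxy)-2-[4-(benzyloxy)phenyl]-8-(4-oxocyclohexa-2,5-dien-1-ylidene)-3,4,8,9-tetrahydro-2H-furo[2,3-h]chromen-9-yl](2,4,6-trihydroxyphenyl)methanone (quinone methide) | O=C(c1c(O)cc(O)cc1O)[C@H]1C(=C2C=CC(=O)C=C2)Oc2cc(OCc4ccccc4)c3c(c12)O[C@@H](c1ccc(OCc4ccccc4)cc1)CC3 | intermediate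
22 | (2S,3S,2'R)-5'-O,4''-O-dibenzyl ether of 23 (cis-fused ketal) | O=C1c2c(O)cc(O)cc2O[C@@]2(c3ccc(O)cc3)Oc3cc(OCc5ccccc5)c4c(c3[C@@H]12)O[C@@H](c1ccc(OCc5ccccc5)cc1)CC4 | intermediate
23 | CNP0179743.1: (2S,3S)-5,7-dihydroxy-2-(4-hydroxyphenyl)chroman-4-one joined through C3–C8' and C2–O7' to (2'R)-5'-hydroxy-2'-(4-hydroxyphenyl)chromane | O=C1c2c(O)cc(O)cc2O[C@@]2(c3ccc(O)cc3)Oc3cc(O)c4c(c3[C@@H]12)O[C@@H](c1ccc(O)cc1)CC4 | target

## Step count and least certain steps

Total: 17 steps. Longest linear sequence: 15 steps (1 → 2 → 3 → 5 → 6 → 10 → 11 → 12 → 13 → 14 → 17 → 18 → 19 → 20 → 22 → 23).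

**Step 16 (proposed new method).**
- Most likely failure: loss of the C3 proton from quinone methide 21 or its protonated form, which aromatises the furan ring and erases C3. Further risks are competing hydride abstraction at flavan C4' or C2', and re-ionisation of the product ketal by the acidic hydroquinone by-product.
- Fallback (known reactions only), from 20 back to 22: the oxidation is separated from the ring closure. 20 is oxidised with DDQ in CH2Cl2/MeOH at low temperature, where methanol in large excess captures the quinone methide, as in the benzylic methoxylation of 4-alkylphenols. This gives the C2 methyl ketal F1 as a mixture of C2 epimers. F1 is then closed to 22 by acid-catalysed ketal exchange (pyridinium p-toluenesulfonate, 4 Å MS, CH2Cl2). O1 replaces the methoxy group and only the cis fusion can form, and this closure runs with neither oxidant nor hydroquinone present.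

**Step 14 (key step).**
- Most likely failure: slow dinitrogen loss at a diazo carbon flanked by two doubly ortho-substituted aryl groups when the catalyst is itself bulky. Thermal side reactions or attack of a ring A oxygen on the carbene may then intrude, and discrimination of the diastereotopic hydrogens may be weaker in the ketone series than for esters.
- Fallback, from 18 back to 22: the carbene is generated with the compact achiral Rh2(esp)2 in CH2Cl2. This should give 19 together with its cis diastereomer F2 (8R,9S), separable because C2' makes the two diastereomeric. F2 is epimerised at C9 (C3 of the target) by brief treatment with DBU to the more stable trans isomer F3 (8R,9R), which has the C3 configuration of 19. Because C2 becomes planar in step 16, F3 is desilylated as in step 15 to the trans tetraphenol F4 and oxidised as in step 16 through the same quinone methide 21 to 22. Control of C3 then rests on separation and stereoconvergence instead of the catalyst; 19 itself continues on the main route.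

**Step 12.**
- Most likely failure: slow oxidative addition and reductive elimination at the bromide with two ortho oxygens, leading to hydrodebromination, and silyl loss or migration under hot tert-butoxide.
- Fallback, from 13 and 16 back to 18: the C3–C8' bond is made on the diazo compound. 13 is iodinated with N-iodosuccinimide to the 8-iodoflavan F5. Ketone 16 is trifluoroacetylated (LiN(SiMe3)2, CF3CO2CH2CF3, THF, −78 °C) to the trifluoroacetyl ketone F6, and detrifluoroacetylative diazo transfer (MsN3, Et3N, MeCN) gives the diazomethyl ketone F7. F5 and F7 are joined by the palladium-catalysed C–H arylation of acyldiazomethanes (Pd(PPh3)4, Ag2CO3, Et3N, toluene, rt), which gives 18 directly. This replaces a hot enolate coupling with a room-temperature coupling that uses an amine base and the more reactive iodide.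

**Step 9.**
- Most likely failure: partial ionisation of the activated 4-benzyloxyphenyl carbinol during the Mitsunobu reaction, eroding the configuration at C2'.
- Fallback, from 11 back to 13: 11 is cyclodehydrated (pyridinium p-toluenesulfonate, toluene, 4 Å MS) to the 4H-chromene F8. C2' is then set by iridium-catalysed asymmetric hydrogenation of this cyclic enol ether ([Ir(cod)(tBu-PHOX)]BArF, ligand enantiomer chosen for 2R, H2, CH2Cl2). No benzylic leaving group is involved, and benzyl ethers survive these conditions.

## Further compounds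

F1 | step 16 | [(2R,9S)-5-(benzyloxy)-2-[4-(benzyloxy)phenyl]-8-(4-hydroxyphenyl)-8-methoxy-3,4,8,9-tetrahydro-2H-furo[2,3-h]chromen-9-yl](2,4,6-trihydroxyphenyl)methanone (C8 epimers) | O=C(c1c(O)cc(O)cc1O)[C@H]1C(OC)(c2ccc(O)cc2)Oc2cc(OCc4ccccc4)c3c(c12)O[C@@H](c1ccc(OCc4ccccc4)cc1)CC3
F2 | step 14 | (2R,8R,9S) cis diastereomer of 19 | O=C(c1c(O[Si](C(C)C)(C(C)C)C(C)C)cc(O[Si](C(C)C)(C(C)C)C(C)C)cc1O[Si](C(C)C)(C(C)C)C(C)C)[C@@H]1[C@H](c2ccc(O[Si](C(C)C)(C(C)C)C(C)C)cc2)Oc2cc(OCc4ccccc4)c3c(c12)O[C@@H](c1ccc(OCc4ccccc4)cc1)CC3
F3 | step 14 | (2R,8R,9R) trans isomer of 19 | O=C(c1c(O[Si](C(C)C)(C(C)C)C(C)C)cc(O[Si](C(C)C)(C(C)C)C(C)C)cc1O[Si](C(C)C)(C(C)C)C(C)C)[C@H]1[C@H](c2ccc(O[Si](C(C)C)(C(C)C)C(C)C)cc2)Oc2cc(OCc4ccccc4)c3c(c12)O[C@@H](c1ccc(OCc4ccccc4)cc1)CC3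
F4 | step 14 | (2R,8R,9R) trans isomer of 20 | O=C(c1c(O)cc(O)cc1O)[C@H]1[C@H](c2ccc(O)cc2)Oc2cc(OCc4ccccc4)c3c(c12)O[C@@H](c1ccc(OCc4ccccc4)cc1)CC3
F5 | step 12 | (2R)-8-iodo-5-(benzyloxy)-2-[4-(benzyloxy)phenyl]-7-{[4-(triisopropylsilyloxy)phenyl]methoxy}-3,4-dihydro-2H-chromene | Ic1c(OCc2ccc(O[Si](C(C)C)(C(C)C)C(C)C)cc2)cc(OCc2ccccc2)c2c1O[C@@H](c1ccc(OCc3ccccc3)cc1)CC2
F6 | step 12 | 4,4,4-trifluoro-1-[2,4,6-tris(triisopropylsilyloxy)phenyl]butane-1,3-dione | O=C(CC(=O)C(F)(F)F)c1c(O[Si](C(C)C)(C(C)C)C(C)C)cc(O[Si](C(C)C)(C(C)C)C(C)C)cc1O[Si](C(C)C)(C(C)C)C(C)C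
F7 | step 12 | 2-diazo-1-[2,4,6-tris(triisopropylsilyloxy)phenyl]ethan-1-one | O=C(C=[N+]=[N-])c1c(O[Si](C(C)C)(C(C)C)C(C)C)cc(O[Si](C(C)C)(C(C)C)C(C)C)cc1O[Si](C(C)C)(C(C)C)C(C)C
F8 | step 9 | 5-(benzyloxy)-2-[4-(benzyloxy)phenyl]-7-{[4-(triisopropylsilyloxy)phenyl]methoxy}-4H-chromene | c1c(OCc2ccc(O[Si](C(C)C)(C(C)C)C(C)C)cc2)cc(OCc2ccccc2)c2c1OC(c1ccc(OCc3ccccc3)cc1)=CC2
A1 | alternative 1 | flavan-fused 2-aryl-3-(2,4,6-trihydroxybenzoyl)benzofuran, tribenzyl ether | O=C(c1c(O)cc(O)cc1O)c1c(-c2ccc(OCc5ccccc5)cc2)oc2cc(OCc5ccccc5)c3c(c12)O[C@@H](c1ccc(OCc5ccccc5)cc1)CC3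
A2 | alternative 1 | triacetic acid lactone (4-hydroxy-6-methyl-2H-pyran-2-one) | CC1=CC(O)=CC(=O)O1
A3 | alternative 2 | target as its 7-O-triisopropylsilyl tribenzyl ether, 5-hydroxyl free | O=C1c2c(O)cc(O[Si](C(C)C)(C(C)C)C(C)C)cc2O[C@@]2(c3ccc(OCc5ccccc5)cc3)Oc3cc(OCc5ccccc5)c4c(c3[C@@H]12)O[C@@H](c1ccc(OCc5ccccc5)cc1)CC4
A4 | alternative 2 | (triisopropylsilyloxy)acetylene | C#CO[Si](C(C)C)(C(C)C)C(C)C
A5 | alternative 3 | pentaacetate of the target | O=C1c2c(OC(C)=O)cc(OC(C)=O)cc2O[C@@]2(c3ccc(OC(C)=O)cc3)Oc3cc(OC(C)=O)c4c(c3[C@@H]12)O[C@@H](c1ccc(OC(C)=O)cc1)CC4
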